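The readings were computed for substances that don't exist, and the scatter is random.

Late in the south-east run, at 15.0 h, product stands at 90.0 %, so about 10.0 % of the substrate has not come through. The argument starts from that reading.

| flask | substrate | reagent | free catalyst | remark | time |
|---|---|---|---|---|---|
| south-east | 20 mM | 30 mM | 2.8 mM | run made earlier |  |
| north | 20 mM | 30 mM | 1.9 mM | run made earlier |  |
| east | 20 mM | 30 mM | 4.2 mM | run made earlier |  |
| north-east | 20 mM | 15 mM | 2.8 mM | run made earlier |  |
| amber | 20 mM | 30.0 mM (fed, over 10 h) | 2.8 mM | all else is in the flask from the start; the feed brings no volume worth counting | 15 h |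
| grey | 20 mM (fed, over 10 h) | 30.0 mM | 2.8 mM | all else is in the flask from the start; the feed brings no volume worth counting | 15 h |
| teal | 20 mM (fed, over 2.5 h) | 30.0 mM | 2.8 mM | all else is in the flask from the start; the feed brings no volume worth counting | 15 h |
| red | 20 mM | 30.0 mM | 2.8 mM | everything together at the start | 15 h |

| south-east: time / h | south-east: product / % | north: time / h | north: product / % | east: time / h | east: product / % | north-east: time / h | north-east: product / % |
|---|---|---|---|---|---|---|---|
| 4.00 | 34.1 | 4.00 | 23.8 | 4.00 | 47.5 | 2.00 | 16.2 |
| 8.00 | 61.4 | 8.00 | 46.1 | 8.00 | 78.0 | 5.00 | 40.2 |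
| 12.0 | 79.7 | 12.0 | 63.7 | 12.0 | 92.8 | 10.0 | 66.0 |
| 15.0 | 90.0 | 15.0 | 74.3 | 15.0 | 96.3 | 15.0 | 74.5 |

(each reading ± 0.5 percentage points)

- the earlier runs were read with a standard deviation of 0.5 percentage points

- the flask that comes out highest in amount of product, in percent of the substrate charged, or "all alike" when all lie within 1.5 percentage points (amber / grey / teal / red / all alike)
- product at the end, in percent of the substrate charged, amber
- product at the end, in percent of the substrate charged, grey
- product at the end, in percent of the substrate charged, teal
- product at the end, in percent of the substrate charged, red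

Two of us read these runs differently, and the flask in dispute is grey. The south-east constant ln(c(start)/c(now))/time is 0.104 h⁻¹ over the first 4.00 h, but 0.236 h⁻¹ over the last stretch, about twice as large. The maker of the forecast reads this as saturation in substrate and steps the flasks through a fitted rate law. It gives red as highest, with amber 85 %, grey 79 %, teal 88 % and red 90 %; of grey it says “runs at low substrate, so it is slowest”.

I hold a simpler view: take one constant for the whole run. The south-east run then reads as a mean half-life of 4.52 h, the time in which c(substrate) halves if the run had one constant throughout, a pseudo-first-order half-life. That is 0.154 h⁻¹. In grey, feed and decay together leave 10.2 mM of substrate at 10 h, which is 51.1 % of the charge. The remaining 5.00 h bring this down to 23.7 %, so grey gives 76.3 % product, less than the forecast says. The same reckoning leaves 12.2 % in teal, so teal gives 87.8 %. Red repeats south-east at 90.0 % and stays highest. For amber, where reagent is fed, my half-life says nothing, and I take the forecast's figure.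

The flasks give red as highest, with amber 85.5 %, grey 72.8 %, teal 85.3 % and red 88.0 %.

    substrate + free catalyst → catalyst intermediate A (k = 1.20 L mol⁻¹ min⁻¹)
    catalyst intermediate B → by-product + catalyst intermediate C (k = 0.0310 min⁻¹)
    catalyst intermediate C → free catalyst + product (k = 0.820 min⁻¹)
    reagent + catalyst intermediate A → catalyst intermediate B (k = 14.0 L mol⁻¹ min⁻¹)

In red, the half-life of substrate by its step with free catalyst shortens from 5.2 h at 4.68 h to 3.8 h at 15.0 h, and 4.52 h lies between them . Grey ends its feed holding 51.8 % of its substrate, and the 1.11 half-lives that follow leave 24.5 %, against 23.7 % reckoned. Teal holds 13.0 % of its substrate at 15.0 h, against 12.2 % reckoned.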